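**Strategy.** The plan rests on cutting the C2–C8 bond of the cyclobutane (tricyclo[5.4.0.0^{2,8}]undecane numbering): the bond between the methyl-bearing quaternary carbon and the bridgehead beside the C9 ketone. The precursor is a cis-fused cycloheptane-1,3-dione carrying a cyclohexene oxide. Because C6 is quaternary, the dianion of the 3,5-dione can form only at C2. That carbanion sits 1,3-diaxial to the epoxide carbon C8 and opens it in a 4-exo fashion. One operation closes the four-membered ring, creates the quaternary centre and leaves the oxygen that becomes the C9 ketone. The bicycle arises from an enantioselective Diels–Alder reaction and a Claisen ring closure.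

Key step: step 10

Remark (assumption): the esterase is taken to hydrolyse the ester group that gives the (2R)-half-ester 4, and the (R)-oxazaborolidinium catalyst to give the (1R,5R,6S) adduct 10; if either sense is opposite, the roles of the two carboxyl groups are exchanged or the enantiomeric catalyst is used.

Step 1
Reactants: 1 dimethyl 2-methylpropanedioate; 2 benzyl chloromethyl ether
Product: 3 dimethyl 2-[(benzyloxy)methyl]-2-methylpropanedioate
Conditions: NaH, THF, 0 °C to rt
Reagents that add atoms: none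
Why: Malonate C-alkylation (SN2 of the sodium enolate on the chloromethyl ether) should give the prochiral quaternary diester.

Step 2
Reactants: 3 dimethyl 2-[(benzyloxy)methyl]-2-methylpropanedioate
Product: 4 (2R)-3-(benzyloxy)-2-(methoxycarbonyl)-2-methylpropanoic acid
Conditions: pig liver esterase, 0.1 M phosphate buffer pH 7.5, NaOH (pH-stat), rt
Reagents that add atoms: water, O
Why: Enzymatic desymmetrisation of a prochiral 2,2-disubstituted malonate, in which hydrolysis of one enantiotopic ester group sets the quaternary stereocentre.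

Step 3
Reactants: 4 (2R)-3-(benzyloxy)-2-(methoxycarbonyl)-2-methylpropanoic acid
Product: 6 methyl (2R)-2-[(benzyloxy)methyl]-2-methyl-3-oxopropanoate, via acid chloride 5 (not isolated)
Conditions: (COCl)2, DMF (cat.), CH2Cl2, 0 °C; then LiAlH(OtBu)3, THF, −78 °C
Reagents that add atoms: none
Why: Partial reduction of an acid chloride by the hindered hydride LiAlH(OtBu)3 (Rosenmund-type) should stop at the aldehyde, leave the ester untouched, and cannot epimerise the quaternary centre.

Step 4
Reactants: 6 methyl (2R)-2-[(benzyloxy)methyl]-2-methyl-3-oxopropanoate; 7 diethyl prop-2-en-1-ylphosphonate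
Product: 8 methyl (2S,3E)-2-[(benzyloxy)methyl]-2-methylhexa-3,5-dienoate
Conditions: 7, n-BuLi, THF, −78 °C; HMPA; then 6, −78 °C to rt
Reagents that add atoms: none
Why: Horner–Wadsworth–Emmons olefination of the non-enolisable aldehyde with the lithiated allylphosphonate should give the terminal 1,3-diene with E geometry from the thermodynamically controlled elimination.

Step 5
Reactants: 8 methyl (2S,3E)-2-[(benzyloxy)methyl]-2-methylhexa-3,5-dienoate; 9 (3E)-pent-3-en-2-one
Product: 10 methyl (2S)-2-[(1R,5R,6S)-6-acetyl-5-methylcyclohex-2-en-1-yl]-3-(benzyloxy)-2-methylpropanoate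
Conditions: (R)-1-(2-methylphenyl)-3,3-diphenyltetrahydro-1H,3H-pyrrolo[1,2-c][1,3,2]oxazaborole (C24H24BNO, 20 mol %), HN(SO2CF3)2 (16 mol %), CH2Cl2, −78 °C to −20 °C
Reagents that add atoms: none
Why: Catalytic enantioselective Diels–Alder reaction in which ortho regiochemistry and endo approach place the acetyl group cis to the quaternary side chain, the E-enone places the ring methyl trans to acetyl, and the chiral Lewis acid selects the enone face.

Step 6
Reactants: 11 (methoxymethyl)diphenylphosphine oxide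
Product: 12 (1-methoxyethyl)diphenylphosphine oxide (racemic)
Conditions: LiN(iPr)2, THF, −78 °C; MeI, −78 °C to 0 °C
Reagents that add atoms: iodomethane, CI
Why: α-Lithiation of the phosphine oxide and C-methylation should give the Horner–Wittig reagent that acts as an acetyl-anion equivalent.

Step 7
Reactants: 10 methyl (2S)-2-[(1R,5R,6S)-6-acetyl-5-methylcyclohex-2-en-1-yl]-3-(benzyloxy)-2-methylpropanoate; 12 (1-methoxyethyl)diphenylphosphine oxide
Product: 15 methyl (2S)-3-(benzyloxy)-2-methyl-2-[(1R,5R,6S)-5-methyl-6-(3-oxobutan-2-yl)cyclohex-2-en-1-yl]propanoate (both epimers at the butan-2-yl carbon), via phosphine oxide adduct 13 (not isolated), via methyl enol ether 14 (not isolated)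
Conditions: 12, LiN(iPr)2, THF, −78 °C; then 10; KOtBu, THF, rt; then 1 M HCl, THF, rt
Reagents that add atoms: water, O
Why: Horner–Wittig homologation (addition of the lithiated α-methoxy phosphine oxide to the ketone, elimination of diphenylphosphinate, enol ether hydrolysis) should turn acetyl into 3-oxobutan-2-yl, the new stereocentre being left uncontrolled because it is erased by enolisation in step 10.

Step 8
Reactants: 15 methyl (2S)-3-(benzyloxy)-2-methyl-2-[(1R,5R,6S)-5-methyl-6-(3-oxobutan-2-yl)cyclohex-2-en-1-yl]propanoate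
Product: 16 (1S,6S,7R,11R)-6-[(benzyloxy)methyl]-2,6,11-trimethylbicyclo[5.4.0]undec-8-ene-3,5-dione (C2 epimers)
Conditions: KOtBu (2.5 equiv), THF (0.01 M), 0 °C to rt; then AcOH
Reagents that add atoms: none
Why: Intramolecular Claisen (ketone–ester) condensation in which the methyl-ketone enolate acylates the ester to close the seven-membered 1,3-dione, driven by diketonate formation, whereas the five-membered product of acylation at the methine cannot form a stabilised enolate and should revert.

Step 9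
Reactants: 16 (1S,6S,7R,11R)-6-[(benzyloxy)methyl]-2,6,11-trimethylbicyclo[5.4.0]undec-8-ene-3,5-dione
Product: 17 (1S,6S,7R,8R,9S,11R)-6-[(benzyloxy)methyl]-8,9-epoxy-2,6,11-trimethylbicyclo[5.4.0]undecane-3,5-dione (C2 epimers)
Conditions: mCPBA, NaHCO3, CH2Cl2, 0 °C
Reagents that add atoms: 3-chloroperoxybenzoic acid, OOC(=O)c1cccc(Cl)c1
Why: Prilezhaev epoxidation of the isolated cis-alkene should occur on the face opposite to the allylic quaternary substituent and the fused seven-membered ring, which puts the epoxide trans to both ring-fusion bonds.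

Step 10
Reactants: 17 (1S,6S,7R,8R,9S,11R)-6-[(benzyloxy)methyl]-8,9-epoxy-2,6,11-trimethylbicyclo[5.4.0]undecane-3,5-dione
Product: 19 (1S,2R,6S,7S,8R,9S,11R)-6-[(benzyloxy)methyl]-9-hydroxy-2,6,11-trimethyltricyclo[5.4.0.0^{2,8}]undecane-3,5-dione, via dilithium dianion 18 (not isolated)
Conditions: LiN(iPr)2 (2.6 equiv), THF, −78 °C to 0 °C; then aq. NH4Cl
Reagents that add atoms: none
Why: Two equivalents of LiN(iPr)2 convert the 3,5-dione into its dianion, whose terminal carbanion at C2 (the only γ-carbon bearing hydrogen, C6 being quaternary) attacks the epoxide carbon C8 anti to the C–O bond, an intramolecular SN2 epoxide opening of the Stork epoxynitrile type combined with the γ-alkylation typical of β-diketone dianions. The cyclobutane closes in the 4-exo-tet mode, which should be preferred to 5-endo attack at C9 because only C8 allows collinear backside approach from the axial C2 and trans-diaxial opening of the cyclohexene oxide. The C2 quaternary centre is fixed by the cis ring fusion, since the carbanion can reach C8 only on the face of the C1–C2 bond; C8 is set by inversion at the epoxide carbon and C9 keeps the epoxide oxygen as its hydroxyl with retention. The step needs C-alkylation at C2 rather than O-alkylation or attack by the central carbon C4: O-alkylation would create a bridgehead enol ether in a bicyclo[3.2.2] frame, and the central carbon of a diketone dianion is far less nucleophilic than the terminal one. Both C2 epimers of 17 converge because C2 becomes planar in the dianion.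

Step 11
Reactants: 19 (1S,2R,6S,7S,8R,9S,11R)-6-[(benzyloxy)methyl]-9-hydroxy-2,6,11-trimethyltricyclo[5.4.0.0^{2,8}]undecane-3,5-dione
Product: 20 (1S,2R,6S,7S,8R,11R)-6-[(benzyloxy)methyl]-2,6,11-trimethyltricyclo[5.4.0.0^{2,8}]undecane-3,5,9-trione
Conditions: Dess–Martin periodinane, NaHCO3, CH2Cl2, rt
Reagents that add atoms: none
Why: Dess–Martin oxidation of the secondary alcohol should give the C9 ketone, the adjacent C8 being a cyclobutane bridgehead that cannot epimerise.

Step 12
Reactants: 20 (1S,2R,6S,7S,8R,11R)-6-[(benzyloxy)methyl]-2,6,11-trimethyltricyclo[5.4.0.0^{2,8}]undecane-3,5,9-trione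
Product: 21 (1S,2R,6S,7S,8R,11R)-6-(hydroxymethyl)-2,6,11-trimethyltricyclo[5.4.0.0^{2,8}]undecane-3,5,9-trione
Conditions: H2 (1 atm), Pd/C (10 wt % Pd), EtOAc, rt
Reagents that add atoms: none
Why: Hydrogenolysis of the benzyl ether frees the primary alcohol at the one stage of the route where no alkene is present.

Step 13
Reactants: 21 (1S,2R,6S,7S,8R,11R)-6-(hydroxymethyl)-2,6,11-trimethyltricyclo[5.4.0.0^{2,8}]undecane-3,5,9-trione
Product: 23 (1S,2R,3R,5R,6S,7S,8R,11R)-3,5-dihydroxy-6-(hydroxymethyl)-2,6,11-trimethyltricyclo[5.4.0.0^{2,8}]undecan-9-one, via 5-hydroxy-3,9-dione 22 (not isolated)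
Conditions: Me4N[BH(OAc)3] (6 equiv), MeCN/AcOH 1:1, −20 °C to rt
Reagents that add atoms: none
Why: Evans–Saksena hydroxyl-directed reduction used twice: the CH2OH-bound acetoxyborohydride should deliver hydride to the C5 ketone from the hydroxymethyl face, and the new C5–O–B–H unit then to C3 to give the trans-3,5-diol, while the undirected C9 ketone is left alone.

Step 14
Reactants: 23 (1S,2R,3R,5R,6S,7S,8R,11R)-3,5-dihydroxy-6-(hydroxymethyl)-2,6,11-trimethyltricyclo[5.4.0.0^{2,8}]undecan-9-one
Product: 24 (1S,2R,3R,5R,6S,7S,8R,11R)-6-({[tert-butyl(dimethyl)silyl]oxy}methyl)-3,5-dihydroxy-2,6,11-trimethyltricyclo[5.4.0.0^{2,8}]undecan-9-one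
Conditions: TBSCl (1.1 equiv), imidazole, DMF, 0 °C
Reagents that add atoms: tert-butyldimethylsilyl chloride, CC(C)(C)[Si](C)(C)Cl
Why: Silylation should be selective for the primary alcohol over the two neopentyl secondary alcohols.

Step 15
Reactants: 24 (1S,2R,3R,5R,6S,7S,8R,11R)-6-({[tert-butyl(dimethyl)silyl]oxy}methyl)-3,5-dihydroxy-2,6,11-trimethyltricyclo[5.4.0.0^{2,8}]undecan-9-one; 25 (2Z)-2-methylbut-2-enoic acid (angelic acid)
Product: 26 (1S,2R,3R,5R,6S,7S,8R,11R)-6-({[tert-butyl(dimethyl)silyl]oxy}methyl)-2,6,11-trimethyl-9-oxotricyclo[5.4.0.0^{2,8}]undecane-3,5-diyl bis[(2Z)-2-methylbut-2-enoate]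
Conditions: 25 (6 equiv), 2,4,6-trichlorobenzoyl chloride, Et3N, toluene, rt; then 24, 80 °C
Reagents that add atoms: none
Why: Yamaguchi esterification through the mixed anhydride should acylate both hindered secondary alcohols without nucleophilic catalysts that isomerise the Z-enoate.

Step 16
Reactants: 26 (1S,2R,3R,5R,6S,7S,8R,11R)-6-({[tert-butyl(dimethyl)silyl]oxy}methyl)-2,6,11-trimethyl-9-oxotricyclo[5.4.0.0^{2,8}]undecane-3,5-diyl bis[(2Z)-2-methylbut-2-enoate]
Product: 27 (1S,2R,3R,5R,6S,7S,8R,11R)-6-(hydroxymethyl)-2,6,11-trimethyl-9-oxotricyclo[5.4.0.0^{2,8}]undecane-3,5-diyl bis[(2Z)-2-methylbut-2-enoate]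
Conditions: HF·pyridine, pyridine, THF, 0 °C to rt
Reagents that add atoms: none
Why: Desilylation under mildly acidic fluoride conditions should free the primary alcohol without acyl migration or angelate isomerisation.

**Compound list**

1 | dimethyl 2-methylpropanedioate | COC(=O)C(C)C(=O)OC | starting material
2 | benzyl chloromethyl ether | ClCOCc1ccccc1 | starting material
3 | dimethyl 2-[(benzyloxy)methyl]-2-methylpropanedioate | COC(=O)C(C)(COCc1ccccc1)C(=O)OC | intermediate
4 | (2R)-3-(benzyloxy)-2-(methoxycarbonyl)-2-methylpropanoic acid | OC(=O)[C@@](C(=O)OC)(C)COCc1ccccc1 | intermediate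
5 | methyl (2S)-2-[(benzyloxy)methyl]-3-chloro-2-methyl-3-oxopropanoate (acid chloride, not isolated) | ClC(=O)[C@@](C(=O)OC)(C)COCc1ccccc1 | intermediate
6 | methyl (2R)-2-[(benzyloxy)methyl]-2-methyl-3-oxopropanoate | O=C[C@@](C(=O)OC)(C)COCc1ccccc1 | intermediate
7 | diethyl prop-2-en-1-ylphosphonate | C=CCP(=O)(OCC)OCC | starting material
8 | methyl (2S,3E)-2-[(benzyloxy)methyl]-2-methylhexa-3,5-dienoate | C=C/C=C/[C@@](C(=O)OC)(C)COCc1ccccc1 | intermediate
9 | (3E)-pent-3-en-2-one | C/C=C/C(C)=O | starting material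
10 | methyl (2S)-2-[(1R,5R,6S)-6-acetyl-5-methylcyclohex-2-en-1-yl]-3-(benzyloxy)-2-methylpropanoate | CC(=O)[C@H]1[C@H](C)CC=C[C@H]1[C@@](C)(COCc1ccccc1)C(=O)OC | intermediate
11 | (methoxymethyl)diphenylphosphine oxide | COCP(=O)(c1ccccc1)c1ccccc1 | starting material
12 | (1-methoxyethyl)diphenylphosphine oxide (racemic) | COC(C)P(=O)(c1ccccc1)c1ccccc1 | intermediate
13 | methyl (2S)-3-(benzyloxy)-2-{(1R,5R,6S)-6-[3-(diphenylphosphoryl)-2-hydroxy-3-methoxybutan-2-yl]-5-methylcyclohex-2-en-1-yl}-2-methylpropanoate (lithium alkoxide in the flask, diastereomer mixture, not isolated) | COC(C)(P(=O)(c1ccccc1)c1ccccc1)C(C)(O)[C@H]1[C@H](C)CC=C[C@H]1[C@@](C)(COCc1ccccc1)C(=O)OC | intermediate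
14 | methyl (2S)-3-(benzyloxy)-2-[(1R,5R,6S)-6-(3-methoxybut-2-en-2-yl)-5-methylcyclohex-2-en-1-yl]-2-methylpropanoate (E/Z mixture, not isolated) | COC(C)=C(C)[C@H]1[C@H](C)CC=C[C@H]1[C@@](C)(COCc1ccccc1)C(=O)OC | intermediate
15 | methyl (2S)-3-(benzyloxy)-2-methyl-2-[(1R,5R,6S)-5-methyl-6-(3-oxobutan-2-yl)cyclohex-2-en-1-yl]propanoate (both epimers at the butan-2-yl carbon) | CC(=O)C(C)[C@H]1[C@H](C)CC=C[C@H]1[C@@](C)(COCc1ccccc1)C(=O)OC | intermediate
16 | (1S,6S,7R,11R)-6-[(benzyloxy)methyl]-2,6,11-trimethylbicyclo[5.4.0]undec-8-ene-3,5-dione (C2 epimers) | CC1C(=O)CC(=O)[C@](C)(COCc2ccccc2)[C@@H]2C=CC[C@@H](C)[C@H]12 | intermediate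
17 | (1S,6S,7R,8R,9S,11R)-6-[(benzyloxy)methyl]-8,9-epoxy-2,6,11-trimethylbicyclo[5.4.0]undecane-3,5-dione (C2 epimers) | CC1C(=O)CC(=O)[C@](C)(COCc2ccccc2)[C@@H]2[C@H]3O[C@H]3C[C@@H](C)[C@H]12 | intermediate
18 | dilithium 2,4-dien-3,5-diolate (dianion) of 17, not isolated | [Li+].[Li+].CC1=C([O-])C=C([O-])[C@](C)(COCc2ccccc2)[C@@H]2[C@H]3O[C@H]3C[C@@H](C)[C@H]12 | intermediate
19 | (1S,2R,6S,7S,8R,9S,11R)-6-[(benzyloxy)methyl]-9-hydroxy-2,6,11-trimethyltricyclo[5.4.0.0^{2,8}]undecane-3,5-dione | O=C1CC(=O)[C@]2(C)[C@@H]3[C@@H]([C@H]2[C@@H](O)C[C@H]3C)[C@@]1(C)COCc1ccccc1 | intermediate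
20 | (1S,2R,6S,7S,8R,11R)-6-[(benzyloxy)methyl]-2,6,11-trimethyltricyclo[5.4.0.0^{2,8}]undecane-3,5,9-trione | O=C1CC(=O)[C@]2(C)[C@@H]3[C@@H]([C@H]2C(=O)C[C@H]3C)[C@@]1(C)COCc1ccccc1 | intermediate
21 | (1S,2R,6S,7S,8R,11R)-6-(hydroxymethyl)-2,6,11-trimethyltricyclo[5.4.0.0^{2,8}]undecane-3,5,9-trione | O=C1CC(=O)[C@]2(C)[C@@H]3[C@@H]([C@H]2C(=O)C[C@H]3C)[C@@]1(C)CO | intermediate
22 | (1S,2R,5R,6S,7S,8R,11R)-5-hydroxy-6-(hydroxymethyl)-2,6,11-trimethyltricyclo[5.4.0.0^{2,8}]undecane-3,9-dione (not isolated) | O[C@@H]1CC(=O)[C@]2(C)[C@@H]3[C@@H]([C@H]2C(=O)C[C@H]3C)[C@@]1(C)CO | intermediate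
23 | (1S,2R,3R,5R,6S,7S,8R,11R)-3,5-dihydroxy-6-(hydroxymethyl)-2,6,11-trimethyltricyclo[5.4.0.0^{2,8}]undecan-9-one | O[C@@H]1C[C@@H](O)[C@]2(C)[C@@H]3[C@@H]([C@H]2C(=O)C[C@H]3C)[C@@]1(C)CO | intermediate
24 | (1S,2R,3R,5R,6S,7S,8R,11R)-6-({[tert-butyl(dimethyl)silyl]oxy}methyl)-3,5-dihydroxy-2,6,11-trimethyltricyclo[5.4.0.0^{2,8}]undecan-9-one | O[C@@H]1C[C@@H](O)[C@]2(C)[C@@H]3[C@@H]([C@H]2C(=O)C[C@H]3C)[C@@]1(C)CO[Si](C)(C)C(C)(C)C | intermediate
25 | (2Z)-2-methylbut-2-enoic acid (angelic acid) | C/C=C(/C)C(=O)O | starting material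
26 | (1S,2R,3R,5R,6S,7S,8R,11R)-6-({[tert-butyl(dimethyl)silyl]oxy}methyl)-2,6,11-trimethyl-9-oxotricyclo[5.4.0.0^{2,8}]undecane-3,5-diyl bis[(2Z)-2-methylbut-2-enoate] | C/C=C(/C)C(=O)O[C@@H]1C[C@@H](OC(=O)/C(C)=C\C)[C@]2(C)[C@@H]3[C@@H]([C@H]2C(=O)C[C@H]3C)[C@@]1(C)CO[Si](C)(C)C(C)(C)C | intermediate
27 | (1S,2R,3R,5R,6S,7S,8R,11R)-6-(hydroxymethyl)-2,6,11-trimethyl-9-oxotricyclo[5.4.0.0^{2,8}]undecane-3,5-diyl bis[(2Z)-2-methylbut-2-enoate] | C/C=C(/C)C(=O)O[C@@H]1C[C@@H](OC(=O)/C(C)=C\C)[C@]2(C)[C@@H]3[C@@H]([C@H]2C(=O)C[C@H]3C)[C@@]1(C)CO | target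

**Step count and risks**

Total step count: 16. Longest linear sequence: 15 (steps 1 to 5 and 7 to 16; step 6 prepares a reagent).

The three steps most likely to fail:

First, step 10 (key step). The second deprotonation at the methine C2 may be slow. The central carbon of the diketonate may open the epoxide in a six-membered closure, or C2 may attack the distal epoxide carbon C9 in a five-membered closure. The fallback changes the activation from a basic dianion to a neutral π-nucleophile with Lewis-acid activation of the epoxide. It sets out from 17, which Me3SiOSO2CF3 and Et3N convert into the 3,5-bis(trimethylsilyloxy)-2,4-diene F1. At −78 °C in CH2Cl2, TiCl4 activates the epoxide, and the terminal carbon of the bis-silyl dienol ether (the nucleophilic site in Chan-type diene alkylations) closes the same C2–C8 bond. Aqueous work-up removes the silyl groups and the fallback comes back to the route at 19.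

Second, step 8. Acylation through the internal methine enolate (five-membered closure) may compete, and attack on the neopentyl ester may be slow, so that intermolecular aldol condensation takes over. The fallback replaces the ester electrophile by a non-enolisable aldehyde. It sets out from 15, which LiAlH4 reduces to the diol F2. Swern oxidation ((COCl)2, DMSO, Et3N) gives the keto aldehyde F3. The kinetic methyl-ketone enolate (LiN(SiMe3)2, THF, −78 °C) then closes the seven-membered ring by aldol addition to give the hydroxy ketone F4. Dess–Martin oxidation of F4 comes back to the route at 16.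

Third, step 5. The hindered diene may be too unreactive toward a β-substituted acyclic enone, and the existing quaternary centre may erode the facial control of the catalyst (mismatched double stereodifferentiation). The fallback uses a more reactive, auxiliary-controlled dienophile. (4R)-4-Benzyl-1,3-oxazolidin-2-one is N-acylated (n-BuLi, (E)-but-2-enoyl chloride) to the crotonyl imide F5. The chelate of F5 with Et2AlCl reacts with 8 at −78 °C to −30 °C, endo and on the face away from the benzyl group, to give the imide adduct F6. Me(MeO)NH·HCl and AlMe3 convert F6 into the Weinreb amide F7 with release of the auxiliary. MeMgBr (THF, −20 °C) then gives the methyl ketone, and the fallback comes back to the route at 10.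

**Further compounds**

F1 | step 10 | 6-[(benzyloxy)methyl]-8,9-epoxy-2,6,11-trimethyl-3,5-bis(trimethylsilyloxy)bicyclo[5.4.0]undeca-2,4-diene (configuration at C1, C6, C7, C8, C9, C11 as in 17) | CC1=C(O[Si](C)(C)C)C=C(O[Si](C)(C)C)[C@](C)(COCc2ccccc2)[C@@H]2[C@H]3O[C@H]3C[C@@H](C)[C@H]12
F2 | step 8 | (2R)-3-(benzyloxy)-2-[(1R,5R,6S)-6-(3-hydroxybutan-2-yl)-5-methylcyclohex-2-en-1-yl]-2-methylpropan-1-ol (diastereomer mixture in the side chain) | CC(O)C(C)[C@H]1[C@H](C)CC=C[C@H]1[C@@](C)(COCc1ccccc1)CO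
F3 | step 8 | (2S)-3-(benzyloxy)-2-methyl-2-[(1R,5R,6S)-5-methyl-6-(3-oxobutan-2-yl)cyclohex-2-en-1-yl]propanal | CC(=O)C(C)[C@H]1[C@H](C)CC=C[C@H]1[C@@](C)(COCc1ccccc1)C=O
F4 | step 8 | 6-[(benzyloxy)methyl]-5-hydroxy-2,6,11-trimethylbicyclo[5.4.0]undec-8-en-3-one (configuration at C1, C6, C7, C11 as in 16; C2 and C5 epimers) | CC1C(=O)CC(O)[C@](C)(COCc2ccccc2)[C@@H]2C=CC[C@@H](C)[C@H]12
F5 | step 5 | (4R)-4-benzyl-3-[(2E)-but-2-enoyl]-1,3-oxazolidin-2-one | O=C1OC[C@@H](Cc2ccccc2)N1C(=O)/C=C/C
F6 | step 5 | methyl (2S)-3-(benzyloxy)-2-methyl-2-[(1R,5R,6S)-5-methyl-6-{[(4R)-4-benzyl-2-oxo-1,3-oxazolidin-3-yl]carbonyl}cyclohex-2-en-1-yl]propanoate | O=C1OC[C@@H](Cc2ccccc2)N1C(=O)[C@H]1[C@H](C)CC=C[C@H]1[C@@](C)(COCc1ccccc1)C(=O)OC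
F7 | step 5 | methyl (2S)-3-(benzyloxy)-2-{(1R,5R,6S)-6-[methoxy(methyl)carbamoyl]-5-methylcyclohex-2-en-1-yl}-2-methylpropanoate | CON(C)C(=O)[C@H]1[C@H](C)CC=C[C@H]1[C@@](C)(COCc1ccccc1)C(=O)OC
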